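**Retrosynthetic overview**
1. Feature: in ring A of the trans-decalin, the C10 methyl and the C4 homoprenyl chain are 1,3-diaxial (both β). A rod-shaped silylethynyl group at C4 stands in for that chain, because it accepts this axial site in a chair-like transition state where a methyl group would not.
2. Key disconnection: C5–C10 and C8–C9, by intramolecular Diels–Alder reaction of triene 20 ((E)-β-methyl enoate C9=C10 plus (E,E)-1-silyloxydiene C5–C8). Rings A and B form in the same step, and C5, C9 and C10 are relayed from C4.
3. After the cycloaddition: C11 ester → vinyl → B-alkyl Suzuki coupling with (E)-β-triflyloxycrotonate 8 (C12–C13). Then ethynyl → vinyl → B-alkyl Suzuki coupling with 1-bromo-2-methylpropene (homoprenyl).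
4. Ring B end game: C8–OTBS → Δ6-8-enone → 1,4-reduction with enolate hydroxylation (7α-OH) → C8 methylenation → ester hydrolysis.
5. Before the cycloaddition: C4 comes from a Cu-catalysed enantioselective SN2' alkynylation of an allylic phosphate. Its chain is joined at C1–C10 by B-alkyl Suzuki coupling of triflate 8 with a dienol made from pent-1-en-4-yne (carboalumination, hydroxymethylation). Then vinyl → enal → silyl dienol ether.

Key step: step 10

Remark on the chemistry: labdane numbering is used throughout and β means the face of the C10 methyl; carbon-delivering building blocks are numbered as starting materials and paraformaldehyde is drawn as its monomer; triflate 8 is prepared once in quantity and drawn on in steps 3 and 14; it is assumed that the antipode of the NHC ligand in step 5 can be chosen so that (S)-14 results.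

**Step 1**
Reactants: 1 pent-1-en-4-yne; 2 trimethylaluminium; 3 paraformaldehyde
Product: 6 (2E)-3-methylhexa-2,5-dien-1-ol, via alkenylalane 4 (not isolated), via lithium alanate 5 (not isolated)
Conditions: Me3Al (2 equiv), Cp2ZrCl2 (0.25 equiv), CH2Cl2, 0 °C to rt; volatiles removed; n-BuLi (1 equiv), hexane, 0 °C; THF, (CH2O)n, rt; dil. HCl
Reagents that add atoms: none
Why: Negishi Zr-catalysed carboalumination adds CH3 and Al syn across the terminal alkyne with Al at the terminus much faster than the parent zirconocene touches the isolated alkene, and the derived alanate is hydroxymethylated by formaldehyde with retention, so the trisubstituted alkene should form E.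

**Step 2**
Reactants: 7 methyl acetoacetate
Product: 8 methyl (2E)-3-{[(trifluoromethyl)sulfonyl]oxy}but-2-enoate
Conditions: Tf2O, 25% aq. Me4NOH, hexanes, 5 °C
Reagents that add atoms: trifluoromethanesulfonic anhydride, O=S(=O)(OS(=O)(=O)C(F)(F)F)C(F)(F)F
Why: O-Triflation of the acetoacetate enolate under biphasic conditions with a non-coordinating ammonium counter-ion goes through the open, non-chelated enolate and should give the E enol triflate, in which the leaving group is trans to the ester.

**Step 3**
Reactants: 6 (2E)-3-methylhexa-2,5-dien-1-ol; 8 (E)-enol triflate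
Product: 10 methyl (2E,7E)-9-hydroxy-3,7-dimethylnona-2,7-dienoate, via bis(9-BBN) adduct 9 (not isolated)
Conditions: 9-BBN (2.2 equiv), THF, 0 °C to rt; then 8, PdCl2(dppf) (5 mol %), K3PO4 (aq.), THF/DMF, rt to 40 °C
Reagents that add atoms: none
Why: B-alkyl Suzuki–Miyaura coupling: one equivalent of 9-BBN masks the hydroxyl as a borinate that the aqueous base later cleaves, the second adds to the monosubstituted alkene far faster than to the trisubstituted one with boron on the terminal carbon (C1), and the C(sp3)–C(sp2) coupling retains the triflate geometry, so the C9=C10 enoate is obtained E beside the untouched E allylic alcohol.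

**Step 4**
Reactants: 10 methyl (2E,7E)-9-hydroxy-3,7-dimethylnona-2,7-dienoate
Product: 11 methyl (2E,7E)-9-[(diethoxyphosphoryl)oxy]-3,7-dimethylnona-2,7-dienoate
Conditions: ClP(O)(OEt)2, Et3N, DMAP (cat.), CH2Cl2, 0 °C to rt
Reagents that add atoms: diethyl chlorophosphate, CCOP(=O)(Cl)OCC
Why: Standard O-phosphorylation of a primary allylic alcohol installs the leaving group needed for copper-catalysed allylic substitution and touches neither alkene.

**Step 5**
Reactants: 11 allylic phosphate; 12 ethynyltrimethylsilane
Product: 14 methyl (2E,7S)-3,7-dimethyl-7-[(trimethylsilyl)ethynyl]nona-2,8-dienoate, via alkynylalane 13 (not isolated)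
Conditions: 12, n-BuLi, THF/hexane, −78 to 0 °C; i-Bu2AlCl, 0 °C to rt; then 11, CuCl2·2H2O (5 mol %), chiral sulfonate-bearing NHC–Ag complex from 1,2-diphenylethylenediamine (2.5 mol %), THF, −30 to −15 °C
Reagents that add atoms: none
Why: NHC–copper-catalysed enantioselective allylic substitution with an alkynylaluminium reagent: the alkynylcopper species attacks the γ-carbon (C4) of the E-trisubstituted allylic phosphate SN2' and anti to the leaving group, the bidentate chiral carbene differentiates the alkene faces and so sets the quaternary C4 as S, and the enoate is not attacked by the alane at this temperature.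

**Step 6**
Reactants: 14 1,4-enyne
Product: 16 methyl (2E,7S)-9-hydroxy-3,7-dimethyl-7-[(trimethylsilyl)ethynyl]non-2-enoate, via B-alkyl-9-BBN 15 (not isolated)
Conditions: 9-BBN (1.3 equiv), THF, 0 °C to rt; 30% H2O2, pH 7 phosphate buffer, 0 °C to rt
Reagents that add atoms: hydrogen peroxide, OO
Why: Brown hydroboration–oxidation: 9-BBN reacts with the monosubstituted alkene far faster than with the silyl-capped alkyne or the electron-poor enoate and places boron on the terminal carbon (C6), while buffered peroxide spares the ester and the C–Si bond and C4 is untouched.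

**Step 7**
Reactants: 16 primary alcohol
Product: 17 methyl (2E,7S)-3,7-dimethyl-9-oxo-7-[(trimethylsilyl)ethynyl]non-2-enoate
Conditions: Dess–Martin periodinane, CH2Cl2, 0 °C to rt
Reagents that add atoms: none
Why: Dess–Martin oxidation stops cleanly at the aldehyde under neutral conditions, and the α-CH2 carries no stereocentre.

**Step 8**
Reactants: 17 aldehyde; 18 (triphenylphosphoranylidene)acetaldehyde
Product: 19 methyl (2E,7S,9E)-3,7-dimethyl-11-oxo-7-[(trimethylsilyl)ethynyl]undeca-2,9-dienoate
Conditions: PhMe, 80 °C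
Reagents that add atoms: none
Why: The Wittig reaction with a stabilised formyl ylide is E-selective and adds C7 and C8, and the enal formed is less electrophilic than the saturated aldehyde, which limits a second olefination.

**Step 9**
Reactants: 19 enal
Product: 20 methyl (2E,7S,8E,10E)-11-[(tert-butyldimethylsilyl)oxy]-3,7-dimethyl-7-[(trimethylsilyl)ethynyl]undeca-2,8,10-trienoate
Conditions: TBSOTf (1.3 equiv), Et3N (2.5 equiv), CH2Cl2, 0 °C to rt
Reagents that add atoms: tert-butyldimethylsilyl triflate, CC(C)(C)[Si](C)(C)OS(=O)(=O)C(F)(F)F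
Why: Soft enolisation (O-silylation of the s-trans enal, then γ-deprotonation at C5 by the amine) gives the 1-silyloxydiene, the s-trans conformer leading to the E enol ether and A1,3 strain with the quaternary C4 leading to the E C5=C6 bond, while the much less Lewis-basic enoate is not silylated.

**Step 10**
Reactants: 20 silyloxytrienoate
Product: 21 methyl (1R,2S,4aR,5S,8aS)-2-[(tert-butyldimethylsilyl)oxy]-5,8a-dimethyl-5-[(trimethylsilyl)ethynyl]-1,2,4a,5,6,7,8,8a-octahydronaphthalene-1-carboxylate (trans-octalin; Δ6, 8β-OTBS, 9β-CO2Me, 10β-CH3, 5α-H, 4α-CH3, 4β-C≡C–TMS)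
Conditions: PhMe (0.01 M), BHT (0.1 equiv), silylated sealed tube, 190 °C
Reagents that add atoms: none
Why: Concerted, asynchronous, suprafacial [4+2] cycloaddition of normal electron demand (a type 1 intramolecular Diels–Alder reaction, closest known class the thermal cyclisation of deca-2,7,9-trienoates to trans-octalins), in which the oxygen donor on C8 puts the large HOMO coefficient on C5 and the ester puts the large LUMO coefficient on C10, so the regiochemistry forced by the tether is also the electronically matched one. Ring A (C10, C1–C5) closes through the four-carbon tether in a chair-like array as C5–C10 forms, and ring B (C5–C10) is the new cyclohexene closed by C5–C10 and C8–C9. The E-enoate geometry is transferred suprafacially, so the C10 methyl and the C9 ester end up cis (both β), and the E,E-diene geometry places C8–O cis to the C5–C4 bond. The ester-endo transition state holds C1 of the tether exo, which gives 5α-H and 10β-CH3 (trans fusion) and an equatorial C9 ester. The only pre-existing stereocentre, C4, selects the diene face, because in the chair tether the axial C4 group faces the C10 methyl and leans over C6–H, so the slim silylethynyl group (A value about 0.4 against about 1.7 kcal/mol for methyl) takes that site, which is the 4β position of the target chain. The step needs endo/exo and facial selectivity: the first rests on secondary overlap of the ester with the electron-rich diene and on the C3/C6–H strain of the exo array, the second on the methyl/ethynyl size difference, while the quaternary C4 also excludes 1,5-H shifts of the diene at the temperature the β,β-disubstituted dienophile requires.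

**Step 11**
Reactants: 21 Diels–Alder adduct
Product: 22 C11 alcohol (21 with 9β-CH2OH in place of CO2Me; Δ6, 8β-OTBS, 4β-C≡C–TMS, all centres as in 21)
Conditions: DIBAL-H (3 equiv), CH2Cl2, −78 to 0 °C; Rochelle salt
Reagents that add atoms: none
Why: DIBAL-H reduces the hindered equatorial ester to the primary alcohol without touching the silyl ether, ring alkene or silylalkyne at low temperature, and no stereocentre is affected.

**Step 12**
Reactants: 22 C11 alcohol
Product: 23 C11 aldehyde (9β-CHO; Δ6, 8β-OTBS, 4β-C≡C–TMS)
Conditions: Dess–Martin periodinane, pyridine, CH2Cl2, 0 °C; used directly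
Reagents that add atoms: none
Why: Buffered Dess–Martin oxidation gives the aldehyde under non-basic conditions, which avoids β-elimination of the C8 silyloxy group that stands antiperiplanar to C9–H, and the equatorial 9β-formyl group is also the thermodynamically preferred epimer.

**Step 13**
Reactants: 23 C11 aldehyde; 24 methyltriphenylphosphonium bromide
Product: 26 9β-vinyl octalin (C11=C12; Δ6, 8β-OTBS, 4β-C≡C–TMS), via methylidenetriphenylphosphorane 25 (not isolated)
Conditions: 24, KHMDS, THF, 0 °C; then 23, −78 to 0 °C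
Reagents that add atoms: none
Why: Wittig methylenation: the small non-stabilised ylide adds to the aldehyde at low temperature faster than it enolises it, giving the vinyl group with C9 unchanged.

**Step 14**
Reactants: 26 9β-vinyl octalin; 8 (E)-enol triflate
Product: 28 methyl (2E)-3-methyl-5-(octalin-9β-yl)pent-2-enoate (9β-CH2CH2C(CH3)=CHCO2Me; Δ6, 8β-OTBS, 4β-C≡C–TMS), via B-alkyl-9-BBN 27 (not isolated)
Conditions: 9-BBN (1.5 equiv), THF, rt; then 8, PdCl2(dppf) (5 mol %), K3PO4 (aq.), THF/DMF, rt to 50 °C
Reagents that add atoms: none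
Why: B-alkyl Suzuki–Miyaura coupling: 9-BBN selects the monosubstituted C11=C12 alkene over the ring alkene and the silylalkyne, and the C(sp3)–C(sp2) coupling with the vinyl triflate proceeds with retention of geometry, so C13=C14 is obtained E.

**Step 15**
Reactants: 28 silylalkyne ester
Product: 29 4β-ethynyl compound (otherwise as 28)
Conditions: K2CO3 (cat.), MeOH, rt
Reagents that add atoms: none
Why: Methanolysis of the C(sp)–Si bond by catalytic methoxide is specific for the alkynylsilane, and the hindered TBS ether and the methyl ester (same alkoxide) are unchanged.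

**Step 16**
Reactants: 29 terminal alkyne
Product: 30 4β-vinyl compound (otherwise as 29)
Conditions: H2 (1 atm), Lindlar catalyst, quinoline, EtOAc, rt, uptake monitored
Reagents that add atoms: none
Why: Lindlar semi-hydrogenation stops at the alkene when hydrogen uptake is monitored, and the poisoned catalyst leaves the di- and trisubstituted alkenes alone.

**Step 17**
Reactants: 30 4β-vinyl compound; 31 1-bromo-2-methylprop-1-ene
Product: 33 4β-(4-methylpent-3-enyl) compound (Δ6, 8β-OTBS, methyl 13E-enoate), via B-alkyl-9-BBN 32 (not isolated)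
Conditions: 9-BBN (2 equiv), THF, 50 °C; then 31, PdCl2(dppf) (10 mol %), K3PO4 (aq.), THF/DMF, 50 °C
Reagents that add atoms: none
Why: B-alkyl Suzuki–Miyaura coupling: 9-BBN adds to the only monosubstituted alkene with boron on the terminal carbon away from the quaternary C4, and coupling with the vinyl bromide completes the homoprenyl chain without touching C4.

**Step 18**
Reactants: 33 8β-silyl ether
Product: 34 Δ6-8β-ol
Conditions: TBAF, THF, rt to 45 °C; aq. NH4Cl
Reagents that add atoms: none
Why: Fluoride cleaves the Si–O bond of the allylic TBS ether, and the ester and alkenes are inert.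

**Step 19**
Reactants: 34 allylic alcohol
Product: 35 Δ6-8-enone
Conditions: Dess–Martin periodinane, CH2Cl2, 0 °C to rt
Reagents that add atoms: none
Why: Dess–Martin oxidation of the secondary allylic alcohol gives the enone under neutral conditions, and the equatorial C9 chain is the stable epimer next to the new ketone.

**Step 20**
Reactants: 35 enone
Product: 37 7α-hydroxy-8-ketone, via potassium enolate 36 (not isolated)
Conditions: K-Selectride (1.1 equiv), THF, −78 °C; then 3-phenyl-2-(phenylsulfonyl)oxaziridine (1.5 equiv), −78 °C; AcOH quench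
Reagents that add atoms: 3-phenyl-2-(phenylsulfonyl)-1,2-oxaziridine, O=S(=O)(N1OC1c1ccccc1)c1ccccc1
Why: Conjugate reduction of a cyclohexenone with a CH β-carbon by a trialkylborohydride gives the Δ7 enolate regiospecifically, and Davis oxidation of it occurs by axial attack on the α face, away from the axial C10 methyl, which sets C7 as the axial 7α-alcohol, while the oxaziridine does not epoxidise the isolated alkenes.

**Step 21**
Reactants: 37 7α-hydroxy-8-ketone
Product: 38 7α-(tert-butyldimethylsilyloxy)-8-ketone
Conditions: TBSOTf, 2,6-lutidine, CH2Cl2, −40 to 0 °C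
Reagents that add atoms: tert-butyldimethylsilyl triflate, CC(C)(C)[Si](C)(C)OS(=O)(=O)C(F)(F)F
Why: A silyl triflate with a hindered pyridine base silylates the hindered axial alcohol without enolising the ketone, which guards C7 against epimerisation and α-ketol shift in the next step.

**Step 22**
Reactants: 38 silyloxy ketone; 39 dibromomethane
Product: 40 methyl 7α-(tert-butyldimethylsilyloxy)-8(17),13E-dienoate
Conditions: Zn, CH2Br2, TiCl4 (pre-aged reagent), THF/CH2Cl2, 0 °C to rt
Reagents that add atoms: none
Why: Takai–Lombardo methylenation: the non-basic gem-dimetallic titanium reagent converts hindered, enolisable ketones into methylidene groups without epimerising C7 or C9 and does not react with esters.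

**Step 23**
Reactants: 40 silyl ether
Product: 41 methyl ester of the target (7α-OH)
Conditions: TBAF, THF, rt to 50 °C; aq. NH4Cl
Reagents that add atoms: none
Why: Fluoride-induced desilylation frees the allylic axial alcohol under non-acidic conditions, so no allylic ionisation at C7 can occur.

**Step 24**
Reactants: 41 methyl ester
Product: 42 (13E)-7α-hydroxy-19-(3-methylbut-2-en-1-yl)labda-8(17),13-dien-15-oic acid (CNP0169778.1)
Conditions: LiOH, THF/MeOH/H2O, 50 °C; then 1 M HCl to pH 3–4, 0 °C
Reagents that add atoms: lithium hydroxide, [Li+].[OH-]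
Why: Saponification of the β,β-disubstituted enoate proceeds by acyl–oxygen cleavage without E/Z isomerisation, and no stereocentre is base-labile at this stage.

**Compound list**
1 | pent-1-en-4-yne | C=CCC#C | starting material
2 | trimethylaluminium | C[Al](C)C | starting material
3 | paraformaldehyde (formaldehyde source, drawn as the monomer) | C=O | starting material
4 | dimethyl[(1E)-2-methylpenta-1,4-dien-1-yl]alumane | C=CC/C(C)=C/[Al](C)C | intermediate
5 | lithium butyldimethyl[(1E)-2-methylpenta-1,4-dien-1-yl]alanate | [Li+].C=CC/C(C)=C/[Al-](C)(C)CCCC | intermediate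
6 | (2E)-3-methylhexa-2,5-dien-1-ol | C=CC/C(C)=C/CO | intermediate
7 | methyl acetoacetate | COC(=O)CC(C)=O | starting material
8 | methyl (2E)-3-{[(trifluoromethyl)sulfonyl]oxy}but-2-enoate | COC(=O)/C=C(\C)OS(=O)(=O)C(F)(F)F | intermediate
9 | bis(9-BBN) adduct of 6 (O-borinate, boron on C1) | C/C(CCCB1C2CCCC1CCC2)=C\COB1C2CCCC1CCC2 | intermediate
10 | methyl (2E,7E)-9-hydroxy-3,7-dimethylnona-2,7-dienoate | COC(=O)/C=C(\C)CCC/C(C)=C/CO | intermediate
11 | methyl (2E,7E)-9-[(diethoxyphosphoryl)oxy]-3,7-dimethylnona-2,7-dienoate | COC(=O)/C=C(\C)CCC/C(C)=C/COP(=O)(OCC)OCC | intermediate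
12 | ethynyltrimethylsilane | C#C[Si](C)(C)C | starting material
13 | diisobutyl[(trimethylsilyl)ethynyl]alumane | CC(C)C[Al](CC(C)C)C#C[Si](C)(C)C | intermediate
14 | methyl (2E,7S)-3,7-dimethyl-7-[(trimethylsilyl)ethynyl]nona-2,8-dienoate | COC(=O)/C=C(\C)CCC[C@](C)(C#C[Si](C)(C)C)C=C | intermediate
15 | B-alkyl-9-BBN from 14 (boron on C6) | COC(=O)/C=C(\C)CCC[C@](C)(C#C[Si](C)(C)C)CCB1C2CCCC1CCC2 | intermediate
16 | methyl (2E,7S)-9-hydroxy-3,7-dimethyl-7-[(trimethylsilyl)ethynyl]non-2-enoate | COC(=O)/C=C(\C)CCC[C@](C)(C#C[Si](C)(C)C)CCO | intermediate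
17 | methyl (2E,7S)-3,7-dimethyl-9-oxo-7-[(trimethylsilyl)ethynyl]non-2-enoate | COC(=O)/C=C(\C)CCC[C@](C)(C#C[Si](C)(C)C)CC=O | intermediate
18 | (triphenylphosphoranylidene)acetaldehyde | O=CC=P(c1ccccc1)(c1ccccc1)c1ccccc1 | starting material
19 | methyl (2E,7S,9E)-3,7-dimethyl-11-oxo-7-[(trimethylsilyl)ethynyl]undeca-2,9-dienoate | COC(=O)/C=C(\C)CCC[C@](C)(C#C[Si](C)(C)C)C/C=C/C=O | intermediate
20 | methyl (2E,7S,8E,10E)-11-[(tert-butyldimethylsilyl)oxy]-3,7-dimethyl-7-[(trimethylsilyl)ethynyl]undeca-2,8,10-trienoate | COC(=O)/C=C(\C)CCC[C@](C)(C#C[Si](C)(C)C)/C=C/C=C/O[Si](C)(C)C(C)(C)C | intermediate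
21 | Diels–Alder adduct, methyl (1R,2S,4aR,5S,8aS)-2-(TBSO)-5,8a-dimethyl-5-[(trimethylsilyl)ethynyl]-1,2,4a,5,6,7,8,8a-octahydronaphthalene-1-carboxylate | CC(C)(C)[Si](C)(C)O[C@H]1C=C[C@H]2[C@@](C)(C#C[Si](C)(C)C)CCC[C@]2(C)[C@H]1C(=O)OC | intermediate
22 | C11 alcohol (9β-CH2OH) | CC(C)(C)[Si](C)(C)O[C@H]1C=C[C@H]2[C@@](C)(C#C[Si](C)(C)C)CCC[C@]2(C)[C@H]1CO | intermediate
23 | C11 aldehyde (9β-CHO) | CC(C)(C)[Si](C)(C)O[C@H]1C=C[C@H]2[C@@](C)(C#C[Si](C)(C)C)CCC[C@]2(C)[C@H]1C=O | intermediate
24 | methyltriphenylphosphonium bromide | C[P+](c1ccccc1)(c1ccccc1)c1ccccc1.[Br-] | starting material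
25 | methylidenetriphenylphosphorane | C=P(c1ccccc1)(c1ccccc1)c1ccccc1 | intermediate
26 | 9β-vinyl octalin | CC(C)(C)[Si](C)(C)O[C@H]1C=C[C@H]2[C@@](C)(C#C[Si](C)(C)C)CCC[C@]2(C)[C@H]1C=C | intermediate
27 | B-alkyl-9-BBN from 26 (boron on C12) | CC(C)(C)[Si](C)(C)O[C@H]1C=C[C@H]2[C@@](C)(C#C[Si](C)(C)C)CCC[C@]2(C)[C@H]1CCB1C2CCCC1CCC2 | intermediate
28 | 13E-enoate with 4β-C≡C–TMS, 8β-OTBS, Δ6 | CC(C)(C)[Si](C)(C)O[C@H]1C=C[C@H]2[C@@](C)(C#C[Si](C)(C)C)CCC[C@]2(C)[C@H]1CC/C(C)=C/C(=O)OC | intermediate
29 | 4β-ethynyl compound | CC(C)(C)[Si](C)(C)O[C@H]1C=C[C@H]2[C@@](C)(C#C)CCC[C@]2(C)[C@H]1CC/C(C)=C/C(=O)OC | intermediate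
30 | 4β-vinyl compound | CC(C)(C)[Si](C)(C)O[C@H]1C=C[C@H]2[C@@](C)(C=C)CCC[C@]2(C)[C@H]1CC/C(C)=C/C(=O)OC | intermediate
31 | 1-bromo-2-methylprop-1-ene | CC(C)=CBr | starting material
32 | B-alkyl-9-BBN from 30 | CC(C)(C)[Si](C)(C)O[C@H]1C=C[C@H]2[C@@](C)(CCB3C4CCCC3CCC4)CCC[C@]2(C)[C@H]1CC/C(C)=C/C(=O)OC | intermediate
33 | 4β-homoprenyl, 8β-OTBS, Δ6 methyl ester | CC(C)(C)[Si](C)(C)O[C@H]1C=C[C@H]2[C@@](C)(CCC=C(C)C)CCC[C@]2(C)[C@H]1CC/C(C)=C/C(=O)OC | intermediate
34 | Δ6-8β-ol | O[C@H]1C=C[C@H]2[C@@](C)(CCC=C(C)C)CCC[C@]2(C)[C@H]1CC/C(C)=C/C(=O)OC | intermediate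
35 | Δ6-8-enone | O=C1C=C[C@H]2[C@@](C)(CCC=C(C)C)CCC[C@]2(C)[C@H]1CC/C(C)=C/C(=O)OC | intermediate
36 | potassium Δ7-enolate | [K+].[O-]C1=CC[C@H]2[C@@](C)(CCC=C(C)C)CCC[C@]2(C)[C@H]1CC/C(C)=C/C(=O)OC | intermediate
37 | 7α-hydroxy-8-ketone | O=C1[C@H](O)C[C@H]2[C@@](C)(CCC=C(C)C)CCC[C@]2(C)[C@H]1CC/C(C)=C/C(=O)OC | intermediate
38 | 7α-TBSO-8-ketone | O=C1[C@H](O[Si](C)(C)C(C)(C)C)C[C@H]2[C@@](C)(CCC=C(C)C)CCC[C@]2(C)[C@H]1CC/C(C)=C/C(=O)OC | intermediate
39 | dibromomethane | BrCBr | starting material
40 | 7α-TBSO-8(17)-ene methyl ester | C=C1[C@H](O[Si](C)(C)C(C)(C)C)C[C@H]2[C@@](C)(CCC=C(C)C)CCC[C@]2(C)[C@H]1CC/C(C)=C/C(=O)OC | intermediate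
41 | methyl ester of the target | C=C1[C@H](O)C[C@H]2[C@@](C)(CCC=C(C)C)CCC[C@]2(C)[C@H]1CC/C(C)=C/C(=O)OC | intermediate
42 | (13E)-7α-hydroxy-19-(3-methylbut-2-en-1-yl)labda-8(17),13-dien-15-oic acid | C=C1[C@H](O)C[C@H]2[C@@](C)(CCC=C(C)C)CCC[C@]2(C)[C@H]1CC/C(C)=C/C(=O)O | target

**Total step count:** 24. **Longest linear sequence:** 23 (steps 1 and 3–24; step 2 is a one-step side branch whose product enters at steps 3 and 14).

**Steps most likely to fail**

Step 10.
- What may go wrong: the β,β-disubstituted enoate may cyclise only at temperatures where loss of silanol from the adduct or drift of the enol ether geometry sets in. The endo/exo and facial preferences may also be too small, so that cis-fused or C4-epimeric octalins form alongside the desired one.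
- Fallback: raise the dienophile activation instead of the temperature. It sets out from 20, which is reduced with DIBAL-H (CH2Cl2, −78 °C) to the silyloxytrienol F1. This is oxidised with MnO2 (CH2Cl2, rt) to the silyloxytrienal F2.
- The lower LUMO and stronger endo preference of the enal should allow the same C5–C10/C8–C9 cycloaddition at clearly lower temperature, or under a bulky aluminium Lewis acid at low temperature.
- The adduct is aldehyde 23, where the route is rejoined, so steps 11 and 12 are not needed.

Step 5.
- What may go wrong: enantioselectivity or SN2' regioselectivity may erode with the silyl-capped alkynyl nucleophile, residual lithium salt may interfere with the catalyst, or isobutyl transfer may compete.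
- Fallback: build C4 by reagent-controlled epoxidation followed by stereospecific substitution. It sets out from 10. Sharpless epoxidation (Ti(OiPr)4, D-(−)-diethyl tartrate, TBHP, 4 Å MS, CH2Cl2, −20 °C) should give the (2R,3R)-epoxy alcohol F3.
- Opening F3 with alkynylalane 13 (excess, PhMe/CH2Cl2, 0 °C) at the tertiary epoxide carbon with inversion should give the alkynyl diol F4.
- Garegg–Samuelsson deoxygenation of the terminal vicinal diol (I2, PPh3, imidazole, PhMe, 90 °C) should return the vinyl group. The route is rejoined at 14.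

Step 20.
- What may go wrong: hydride delivery to the hindered C6 may be slow enough for 1,2-reduction to compete, the enolate may equilibrate towards C9 before it is oxidised, or the axial alcohol may epimerise on basic work-up.
- Fallback: a neutral, two-stage sequence that sets out from 35. Rhodium-catalysed 1,4-hydrosilylation (Et3SiH, RhCl(PPh3)3, PhMe, 50 °C) should give the isolable triethylsilyl enol ether F5.
- Rubottom oxidation of F5 with one equivalent of dimethyldioxirane (acetone/CH2Cl2, −78 °C) attacks the most electron-rich alkene from the α face and should give the silyloxy epoxide F6.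
- F6 is opened and desilylated with AcOH/THF/H2O. The route is rejoined at 37.

**Further compounds**
F1 | step 10 | silyloxytrienol, (2E,7S,8E,10E)-11-[(tert-butyldimethylsilyl)oxy]-3,7-dimethyl-7-[(trimethylsilyl)ethynyl]undeca-2,8,10-trien-1-ol | OC/C=C(\C)CCC[C@](C)(C#C[Si](C)(C)C)/C=C/C=C/O[Si](C)(C)C(C)(C)C
F2 | step 10 | silyloxytrienal, (2E,7S,8E,10E)-11-[(tert-butyldimethylsilyl)oxy]-3,7-dimethyl-7-[(trimethylsilyl)ethynyl]undeca-2,8,10-trienal | O=C/C=C(\C)CCC[C@](C)(C#C[Si](C)(C)C)/C=C/C=C/O[Si](C)(C)C(C)(C)C
F3 | step 5 | (2R,3R)-epoxy alcohol, methyl (2E)-6-[(2R,3R)-3-(hydroxymethyl)-2-methyloxiran-2-yl]-3-methylhex-2-enoate | COC(=O)/C=C(\C)CCC[C@@]1(C)O[C@@H]1CO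
F4 | step 5 | alkynyl diol, methyl (2E,7R,8S)-8,9-dihydroxy-3,7-dimethyl-7-[(trimethylsilyl)ethynyl]non-2-enoate | COC(=O)/C=C(\C)CCC[C@](C)(C#C[Si](C)(C)C)[C@H](O)CO
F5 | step 20 | triethylsilyl enol ether (Δ7, 8-OTES) | CC[Si](CC)(CC)OC1=CC[C@H]2[C@@](C)(CCC=C(C)C)CCC[C@]2(C)[C@H]1CC/C(C)=C/C(=O)OC
F6 | step 20 | silyloxy epoxide (7α,8α-epoxy-8β-OTES) | CC[Si](CC)(CC)O[C@@]12O[C@@H]1C[C@H]3[C@@](C)(CCC=C(C)C)CCC[C@]3(C)[C@H]2CC/C(C)=C/C(=O)OC
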